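The cycloheptenone ring is opened at the C4–C5 bond (azulenone numbering: C4 carries the ester oxygen, C5 is the ring CH2). The sequence O–C4–C5–C6(CH3)=C7–C8(=O) is a vinylogous aldol retron, and because C8a is quaternary the C8 ketone can enolise only towards the C6 methyl groups. One intramolecular vinylogous Mukaiyama aldol reaction therefore closes the seven-membered ring, creates the C4 carbinol stereocentre and leaves the enone in place. Its precursor is a fully substituted cyclopentane carrying a formyl group at C3a, a 3-methylbut-2-enoyl group at C8a and the tertiary isopropyl carbinol at C3.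

Key step: step 6

Assumption: the target is the (3R,3aS,4S,8aS) enantiomer encoded in the SMILES; azulenone numbering of the target is used for all atoms, and the absolute configuration comes from the chiral copper catalyst of step 1.

Step 1
Reactants: 1 3-methylcyclopent-2-en-1-one; 2 (2-methylprop-1-en-1-yl)magnesium bromide
Product: 5 (2S,3R)-2-(hydroxymethyl)-3-methyl-3-(2-methylprop-1-en-1-yl)cyclopentan-1-one, via alkenylalane 3 (not isolated), via aluminium enolate 4 (not isolated)
Conditions: 2, Me2AlCl, Et2O, 0 °C; CuTC (copper thiophene-2-carboxylate, C5H3CuO2S, 5 mol%), chiral diarylphosphinamine ligand (enantiomer giving the R quaternary centre, 5.5 mol%), 1, Et2O, −30 °C; then monomeric CH2O in THF, −78 → −40 °C; aq. NH4Cl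
Reagents that add atoms: formaldehyde, C=O
Why: Copper-catalysed asymmetric conjugate addition of the alkenylalane to the β-methyl enone creates the quaternary centre (future C8a) under ligand control, and the regiodefined aluminium enolate then adds to formaldehyde (aldol reaction) on the face opposite the bulky 2-methylprop-1-enyl group, which places the hydroxymethyl group at the future C3a cis to the methyl group.

Step 2
Reactants: 5 (2S,3R)-2-(hydroxymethyl)-3-methyl-3-(2-methylprop-1-en-1-yl)cyclopentan-1-one
Product: 6 (1R,2S,3R)-2-(hydroxymethyl)-3-methyl-3-(2-methylprop-1-en-1-yl)-1-(propan-2-yl)cyclopentan-1-ol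
Conditions: i-PrMgCl (3 equiv), LaCl3·2LiCl (0.3 equiv), THF, −20 → 0 °C; aq. NH4Cl
Reagents that add atoms: isopropylmagnesium chloride, CC(C)[Mg]Cl
Why: Lanthanum-promoted Grignard 1,2-addition should take place on the ketone face anti to the adjacent hydroxymethyl substituent, which fixes the tertiary carbinol (future C3) with OH cis to CH2OH and the isopropyl group trans to it.

Step 3
Reactants: 6 (1R,2S,3R)-2-(hydroxymethyl)-3-methyl-3-(2-methylprop-1-en-1-yl)-1-(propan-2-yl)cyclopentan-1-ol
Product: 8 (1S,2S,3R)-3-hydroxy-2-(hydroxymethyl)-1-methyl-3-(propan-2-yl)cyclopentane-1-carbaldehyde, via ozonide 7 (not isolated)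
Conditions: O3, CH2Cl2, −78 °C; then Me2S, −78 °C → rt
Reagents that add atoms: ozone, [O-][O+]=O
Why: Ozonolysis with reductive work-up cleaves the only C=C bond and leaves the alkene CH carbon as the aldehyde (future C8) on the quaternary centre; no stereocentre is touched.

Step 4
Reactants: 8 (1S,2S,3R)-3-hydroxy-2-(hydroxymethyl)-1-methyl-3-(propan-2-yl)cyclopentane-1-carbaldehyde; 2 (2-methylprop-1-en-1-yl)magnesium bromide
Product: 9 (1R,2S,3S)-3-(1-hydroxy-3-methylbut-2-en-1-yl)-2-(hydroxymethyl)-3-methyl-1-(propan-2-yl)cyclopentan-1-ol (both epimers at the side-chain carbinol)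
Conditions: 2 (3.5 equiv), THF, 0 °C → rt; aq. NH4Cl
Reagents that add atoms: none
Why: Grignard addition to the aldehyde (after deprotonation of the two hydroxyl groups) brings in the future C7, C6, C5 and the C6 methyl group; the new carbinol centre forms as a mixture and is removed by oxidation in step 5.

Step 5
Reactants: 9 (1R,2S,3S)-3-(1-hydroxy-3-methylbut-2-en-1-yl)-2-(hydroxymethyl)-3-methyl-1-(propan-2-yl)cyclopentan-1-ol
Product: 10 (1R,2R,5S)-2-hydroxy-5-methyl-5-(3-methylbut-2-enoyl)-2-(propan-2-yl)cyclopentane-1-carbaldehyde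
Conditions: Dess–Martin periodinane (2.5 equiv), NaHCO3, CH2Cl2, 0 °C → rt
Reagents that add atoms: none
Why: Dess–Martin oxidation turns the secondary allylic alcohol into the enone and the primary alcohol into the aldehyde while the tertiary alcohol is inert; the aldehyde α-carbon keeps its configuration, which is also the more stable one (formyl trans to isopropyl and to the acyl group).

Step 6
Reactants: 10 (1R,2R,5S)-2-hydroxy-5-methyl-5-(3-methylbut-2-enoyl)-2-(propan-2-yl)cyclopentane-1-carbaldehyde
Product: 13 (3R,3aS,4S,8aS)-3,4-dihydroxy-6,8a-dimethyl-3-(propan-2-yl)-2,3,3a,4,5,8a-hexahydroazulen-8(1H)-one, via silyl dienol ether 11 (not isolated), via silylated cycloheptenone 12 (not isolated)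
Conditions: TMSOTf (3.5 equiv), i-Pr2NEt (3.0 equiv), CH2Cl2, −78 → −10 °C; then AcOH/THF/H2O, rt
Reagents that add atoms: none
Why: TMSOTf silylates the tertiary alcohol and, with the amine, converts the enone into the silyl dienol ether 11 (only γ-protons are available because C8a is quaternary, and the aldehyde α-hydrogen sits between two fully substituted carbons); the excess TMSOTf activates the aldehyde, the diene terminus C5 attacks it, and silyl transfer gives 12, which is desilylated on acidic work-up. The closest known reaction type is the intramolecular vinylogous Mukaiyama aldol reaction, run as a one-pot enol silane formation and aldol addition. The seven-membered ring closes in a 7-(enolendo)-exo-trig mode through the γ-carbon, whereas attack through the α-carbon C7 would be a 5-(enolendo)-exo-trig closure, which is stereoelectronically disfavoured, so the tether enforces γ-selectivity. The new stereocentre C4 is controlled by the trans-disposed substituents of the cyclopentane: in the chair-like transition state leading to the trans-fused bicycle the silyl-activated carbonyl oxygen should point to the α-face, away from the β-oriented C8a methyl and C3 silyloxy groups, which gives the equatorial 4S alcohol. The step needs γ- over α-attack and ketone over aldehyde enolisation, and both are secured by the substrate as described.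

Step 7
Reactants: 13 (3R,3aS,4S,8aS)-3,4-dihydroxy-6,8a-dimethyl-3-(propan-2-yl)-2,3,3a,4,5,8a-hexahydroazulen-8(1H)-one; 14 4-acetoxy-3-methoxybenzoic acid
Product: 15 (3R,3aS,4S,8aS)-3-hydroxy-6,8a-dimethyl-8-oxo-3-(propan-2-yl)-1,2,3,3a,4,5,8,8a-octahydroazulen-4-yl 4-acetoxy-3-methoxybenzoate
Conditions: 14 (1.5 equiv), DCC (1.6 equiv), DMAP (0.3 equiv), CH2Cl2, 0 °C → rt
Reagents that add atoms: none
Why: Steglich esterification should acylate only the secondary C4 hydroxyl, the tertiary C3 hydroxyl beside the isopropyl group being too hindered, and proceeds with retention at C4.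

Step 8
Reactants: 15 (3R,3aS,4S,8aS)-3-hydroxy-6,8a-dimethyl-8-oxo-3-(propan-2-yl)-1,2,3,3a,4,5,8,8a-octahydroazulen-4-yl 4-acetoxy-3-methoxybenzoate
Product: 16 (3R,3aS,4S,8aS)-3-hydroxy-6,8a-dimethyl-8-oxo-3-(propan-2-yl)-1,2,3,3a,4,5,8,8a-octahydroazulen-4-yl 4-hydroxy-3-methoxybenzoate
Conditions: pyrrolidine (1.2 equiv), CH2Cl2, 0 °C
Reagents that add atoms: none
Why: Aminolysis (acyl transfer to pyrrolidine) should cleave the electron-poor aryl acetate much faster than the hindered benzoate and avoids basic conditions that could eliminate the vinylogous β-acyloxy ketone.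

Compound list
1 | 3-methylcyclopent-2-en-1-one | CC1=CC(=O)CC1 | starting material
2 | (2-methylprop-1-en-1-yl)magnesium bromide (THF solution) | CC(C)=C[Mg]Br | starting material
3 | dimethyl(2-methylprop-1-en-1-yl)alane | C[Al](C)C=C(C)C | intermediate (not isolated)
4 | dimethylaluminium (R)-3-methyl-3-(2-methylprop-1-en-1-yl)cyclopent-1-en-1-olate | CC(C)=C[C@@]1(C)CCC(O[Al](C)C)=C1 | intermediate (not isolated)
5 | (2S,3R)-2-(hydroxymethyl)-3-methyl-3-(2-methylprop-1-en-1-yl)cyclopentan-1-one | CC(C)=C[C@@]1(C)CCC(=O)[C@@H]1CO | intermediate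
6 | (1R,2S,3R)-2-(hydroxymethyl)-3-methyl-3-(2-methylprop-1-en-1-yl)-1-(propan-2-yl)cyclopentan-1-ol | CC(C)=C[C@@]1(C)CC[C@@](O)(C(C)C)[C@@H]1CO | intermediate
7 | ozonide of 6 (5,5-dimethyl-1,2,4-trioxolan-3-yl group on the quaternary carbon) | CC1(C)OOC(O1)[C@@]2(C)CC[C@@](O)(C(C)C)[C@@H]2CO | intermediate (not isolated)
8 | (1S,2S,3R)-3-hydroxy-2-(hydroxymethyl)-1-methyl-3-(propan-2-yl)cyclopentane-1-carbaldehyde | O=C[C@@]1(C)CC[C@@](O)(C(C)C)[C@@H]1CO | intermediate
9 | (1R,2S,3S)-3-(1-hydroxy-3-methylbut-2-en-1-yl)-2-(hydroxymethyl)-3-methyl-1-(propan-2-yl)cyclopentan-1-ol, both epimers at the side-chain carbinol | CC(C)=CC(O)[C@@]1(C)CC[C@@](O)(C(C)C)[C@@H]1CO | intermediate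
10 | (1R,2R,5S)-2-hydroxy-5-methyl-5-(3-methylbut-2-enoyl)-2-(propan-2-yl)cyclopentane-1-carbaldehyde | CC(C)=CC(=O)[C@@]1(C)CC[C@@](O)(C(C)C)[C@@H]1C=O | intermediate
11 | (1R,2R,5S)-5-methyl-5-[(1Z)-3-methyl-1-(trimethylsilyloxy)buta-1,3-dien-1-yl]-2-(propan-2-yl)-2-(trimethylsilyloxy)cyclopentane-1-carbaldehyde | C=C(C)/C=C(\O[Si](C)(C)C)[C@@]1(C)CC[C@@](O[Si](C)(C)C)(C(C)C)[C@@H]1C=O | intermediate (not isolated)
12 | (3R,3aS,4S,8aS)-6,8a-dimethyl-3-(propan-2-yl)-3,4-bis(trimethylsilyloxy)-2,3,3a,4,5,8a-hexahydroazulen-8(1H)-one | C[Si](C)(C)O[C@H]1CC(C)=CC(=O)[C@@]2(C)CC[C@@](O[Si](C)(C)C)(C(C)C)[C@H]12 | intermediate (not isolated)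
13 | (3R,3aS,4S,8aS)-3,4-dihydroxy-6,8a-dimethyl-3-(propan-2-yl)-2,3,3a,4,5,8a-hexahydroazulen-8(1H)-one | O[C@H]1CC(C)=CC(=O)[C@@]2(C)CC[C@@](O)(C(C)C)[C@H]12 | intermediate
14 | 4-acetoxy-3-methoxybenzoic acid | COc1cc(C(=O)O)ccc1OC(C)=O | starting material
15 | (3R,3aS,4S,8aS)-3-hydroxy-6,8a-dimethyl-8-oxo-3-(propan-2-yl)-1,2,3,3a,4,5,8,8a-octahydroazulen-4-yl 4-acetoxy-3-methoxybenzoate | COc1cc(C(=O)O[C@H]2CC(C)=CC(=O)[C@@]3(C)CC[C@@](O)(C(C)C)[C@H]23)ccc1OC(C)=O | intermediate
16 | (3R,3aS,4S,8aS)-3-hydroxy-6,8a-dimethyl-8-oxo-3-(propan-2-yl)-1,2,3,3a,4,5,8,8a-octahydroazulen-4-yl 4-hydroxy-3-methoxybenzoate | COc1cc(C(=O)O[C@H]2CC(C)=CC(=O)[C@@]3(C)CC[C@@](O)(C(C)C)[C@H]23)ccc1O | target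

Total step count: 8. Longest linear sequence: 8 steps (1 → 16).

Steps most likely to fail

Step 6 (key step). The silyl triflate may consume the hindered aldehyde (O-silylation or enol silane formation) faster than the diene terminus attacks it, or the dienol ether may revert to the enone, so that ring closure stalls. The fallback sets out from 10 and returns at 13. The tertiary alcohol of 10 is silylated (TESOTf, 2,6-lutidine, CH2Cl2, −78 °C) to give (1R,2R,5S)-5-methyl-5-(3-methylbut-2-enoyl)-2-(propan-2-yl)-2-(triethylsilyloxy)cyclopentane-1-carbaldehyde F1. Both carbonyl groups of F1 are then complexed with Al(O-2,6-Ph2C6H3)3 (aluminium tris(2,6-diphenylphenoxide), 2.2 equiv) in toluene at −78 °C and the γ-methyl group is deprotonated with LDA. The lithium dienolate should close the same C4–C5 bond in a direct, non-silyl vinylogous aldol reaction and give (3R,3aS,4S,8aS)-4-hydroxy-6,8a-dimethyl-3-(propan-2-yl)-3-(triethylsilyloxy)-2,3,3a,4,5,8a-hexahydroazulen-8(1H)-one F2. Aqueous HCl in THF removes the silyl ether and gives 13.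

Step 1. Transfer of the β,β-disubstituted alkenyl group to the hindered β-carbon of the five-membered enone may be sluggish or poorly face-selective, and the aluminium enolate may be protonated before the aldol. The fallback sets out from 2 and returns at enolate 4, and hence at 5. Grignard reagent 2 is added to 3-ethoxycyclopent-2-en-1-one F3 and the adduct is hydrolysed with dilute acid (Stork–Danheiser sequence) to give 3-(2-methylprop-1-en-1-yl)cyclopent-2-en-1-one F4. The quaternary centre is then created with the roles exchanged, by copper-catalysed asymmetric 1,4-addition of Me3Al (CuTC, chiral phosphoramidite ligand, Et2O, −30 °C). This should deliver the same dimethylaluminium enolate 4, which is trapped with formaldehyde as in step 1.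

Step 2. The branched Grignard reagent may enolise the hindered ketone or reduce it by β-hydride transfer instead of adding. The fallback sets out from 5 and returns at 6. Prop-1-en-2-ylmagnesium bromide (LaCl3·2LiCl, THF, 0 °C), which is less hindered and cannot transfer a β-hydride, is added to 5 to give (1S,2S,3R)-2-(hydroxymethyl)-3-methyl-3-(2-methylprop-1-en-1-yl)-1-(prop-1-en-2-yl)cyclopentan-1-ol F5. Chemoselective hydrogenation of the 1,1-disubstituted alkene in the presence of the trisubstituted one (H2, RhCl(PPh3)3, benzene) should then give 6.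

Further compounds
F1 | step 6 | (1R,2R,5S)-5-methyl-5-(3-methylbut-2-enoyl)-2-(propan-2-yl)-2-(triethylsilyloxy)cyclopentane-1-carbaldehyde | CC(C)=CC(=O)[C@@]1(C)CC[C@@](O[Si](CC)(CC)CC)(C(C)C)[C@@H]1C=O
F2 | step 6 | (3R,3aS,4S,8aS)-4-hydroxy-6,8a-dimethyl-3-(propan-2-yl)-3-(triethylsilyloxy)-2,3,3a,4,5,8a-hexahydroazulen-8(1H)-one | O[C@H]1CC(C)=CC(=O)[C@@]2(C)CC[C@@](O[Si](CC)(CC)CC)(C(C)C)[C@H]12
F3 | step 1 | 3-ethoxycyclopent-2-en-1-one | CCOC1=CC(=O)CC1
F4 | step 1 | 3-(2-methylprop-1-en-1-yl)cyclopent-2-en-1-one | CC(C)=CC1=CC(=O)CC1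
F5 | step 2 | (1S,2S,3R)-2-(hydroxymethyl)-3-methyl-3-(2-methylprop-1-en-1-yl)-1-(prop-1-en-2-yl)cyclopentan-1-ol | CC(C)=C[C@@]1(C)CC[C@@](O)(C(C)=C)[C@@H]1CO
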